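**Assumption:** the peroxide ring is taken to arise in nature by 6-exo attack of a C7 tertiary hydroperoxide on an electrophilic C4 of the polyketide chain; hexa-1,5-diyne and (7-bromoheptyl)benzene are taken as catalogue chemicals.

## Retrosynthetic overview

1. Target ⇐ diimide saturation ⇐ two successive olefinations (Wittig, then Horner–Wadsworth–Emmons) of (3R,6R)-3,6-dimethyl-1,2-dioxane-3,6-dicarbaldehyde. The trans-dimethyl core is C2-symmetric, so its two formyl groups are homotopic and either may take either chain.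
2. Dialdehyde ⇐ periodate cleavage of a bis(1,2-diol) carried on the finished peroxide ring.
3. The 1,2-dioxane is closed as in the assumed biogenesis, by a tertiary hydroperoxide attacking the second oxidised carbon 6-exo. One H2O2 is inserted in one flask between the two tertiary carbons of a C2-symmetric bis-epoxide, each C–O bond with inversion, which sets both quaternary centres at once.
4. Bis-epoxide ⇐ double Sharpless epoxidation of (2E,6E)-3,6-dimethylocta-2,6-diene-1,8-diol ⇐ double Negishi methylalumination/hydroxymethylation of hexa-1,5-diyne.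
5. Ring order: there is only one ring, formed in step 3 before either side chain is attached.

## Route

**Step 1**
Reactants: 1 hexa-1,5-diyne
Product: 4 (2E,6E)-3,6-dimethylocta-2,6-diene-1,8-diol, via bis(alkenyl)alane 2 (not isolated), via dilithium bis(alkenylaluminate) 3 (not isolated)
Conditions: Me3Al (5 equiv), Cp2ZrCl2 (0.5 equiv), CH2Cl2, 0 °C to rt; volatiles removed; n-BuLi (2.1 equiv), THF/hexane, −78 °C; (CH2O)n, rt; aq. HCl
Reagents that add atoms: trimethylaluminium C[Al](C)C; formaldehyde (as paraformaldehyde) C=O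
Why: Negishi zirconium-catalysed methylalumination adds Me and Al syn across each terminal alkyne with Me on the internal carbon, and the derived alkenylaluminate is hydroxymethylated with retention, so both trisubstituted alkenes are E as in the classical geraniol synthesis.

**Step 2**
Reactants: 4 (2E,6E)-3,6-dimethylocta-2,6-diene-1,8-diol
Product: 5 (2S,3S,6S,7S)-2,3:6,7-diepoxy-3,6-dimethyloctane-1,8-diol
Conditions: Ti(OiPr)4 (10 mol%), L-(+)-diethyl tartrate (12 mol%), t-BuOOH (2.5 equiv), 4 Å MS, CH2Cl2, −20 °C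
Reagents that add atoms: tert-butyl hydroperoxide CC(C)(C)OO
Why: Double Sharpless asymmetric epoxidation, in which L-(+)-tartrate epoxidises each (E)-3-methylallylic alcohol on the same face as in geraniol (2S,3S); running it twice on a C2-symmetric diene raises the ee of the C2 product (Horeau effect) and the minor meso bis-epoxide is a separable diastereomer.

**Step 3**
Reactants: 5 (2S,3S,6S,7S)-2,3:6,7-diepoxy-3,6-dimethyloctane-1,8-diol
Product: 7 (1S,1'S)-1,1'-[(3R,6R)-3,6-dimethyl-1,2-dioxane-3,6-diyl]di(ethane-1,2-diol), via hydroperoxy epoxide 6 (not isolated)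
Conditions: anhydrous H2O2 in Et2O (5 equiv, ca. 1 M), H3PMo12O40 (5 mol%), Et2O/THF, 0 °C to rt
Reagents that add atoms: hydrogen peroxide OO
Why: Proposed new method: a one-flask double perhydrolysis in which H3PMo12O40-activated H2O2 first opens one epoxide at its tertiary carbon with inversion (known phosphomolybdic-acid perhydrolysis of trisubstituted epoxides) and the tertiary hydroperoxide so formed then opens the second epoxide 6-exo at its tertiary carbon, again with inversion (closest known reaction type: acid-catalysed hydroperoxide–epoxide cyclisation to 1,2-dioxanes), so the two (S) epoxide carbons become the (3R,6R) peroxide carbons and the trans-dimethyl ring follows from the reagent-controlled epoxide configurations, not from any ring bias.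

**Step 4**
Reactants: 7 (1S,1'S)-1,1'-[(3R,6R)-3,6-dimethyl-1,2-dioxane-3,6-diyl]di(ethane-1,2-diol)
Product: 8 (3R,6R)-3,6-dimethyl-1,2-dioxane-3,6-dicarbaldehyde
Conditions: NaIO4 (2.5 equiv), THF/H2O, 0 °C; extracted and kept as a CH2Cl2 solution
Reagents that add atoms: none
Why: Malaprade glycol cleavage removes both carbinol stereocentres, leaves the two quaternary peroxide carbons and the di-tert-alkyl O–O bond untouched, and gives a C2-symmetric dialdehyde with homotopic formyl groups.

**Step 5**
Reactants: 9 (7-bromoheptyl)benzene; 10 triphenylphosphine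
Product: 11 triphenyl(7-phenylheptyl)phosphonium bromide
Conditions: MeCN, reflux
Reagents that add atoms: none
Why: SN2 quaternisation of a primary bromide by PPh3 (phosphonium salt formation).

**Step 6**
Reactants: 8 (3R,6R)-3,6-dimethyl-1,2-dioxane-3,6-dicarbaldehyde; 11 triphenyl(7-phenylheptyl)phosphonium bromide
Product: 13 (3R,6R)-3,6-dimethyl-6-[(1Z)-8-phenyloct-1-en-1-yl]-1,2-dioxane-3-carbaldehyde, via phosphorus ylide 12 (not isolated)
Conditions: 11 (1 equiv), NaN(SiMe3)2 (0.95 equiv), THF, −78 to 0 °C; then added to 8 (3 equiv, excess recovered), THF, −78 °C to rt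
Reagents that add atoms: none
Why: Wittig olefination with a non-stabilised ylide (Z-selective, geometry irrelevant later), where the C2 symmetry of 8 makes either formyl group give the same product, excess dialdehyde enforces mono-reaction, and the fully substituted peroxide carbons cannot undergo Kornblum–DeLaMare cleavage under base.

**Step 7**
Reactants: 13 (3R,6R)-3,6-dimethyl-6-[(1Z)-8-phenyloct-1-en-1-yl]-1,2-dioxane-3-carbaldehyde; 14 (diethoxyphosphoryl)acetic acid
Product: 16 (2E)-3-{(3R,6R)-3,6-dimethyl-6-[(1Z)-8-phenyloct-1-en-1-yl]-1,2-dioxan-3-yl}prop-2-enoic acid, via dilithio phosphonoacetate 15 (not isolated)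
Conditions: 14 (1.5 equiv), n-BuLi (3.0 equiv), THF, −78 to 0 °C; then 13, 0 °C to rt; cold aq. HCl to pH 3
Reagents that add atoms: none
Why: Horner–Wadsworth–Emmons reaction of the phosphonoacetic acid dianion gives the (E)-enoic acid directly, so no ester hydrolysis is needed, and the aldehyde has no α-hydrogen and can only add the nucleophile.

**Step 8**
Reactants: 16 (2E)-3-{(3R,6R)-3,6-dimethyl-6-[(1Z)-8-phenyloct-1-en-1-yl]-1,2-dioxan-3-yl}prop-2-enoic acid
Product: 18 3-[(3R,6S)-3,6-dimethyl-6-(8-phenyloctyl)-1,2-dioxan-3-yl]propanoic acid, via monoalkene acid 17 (not isolated)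
Conditions: KO2CN=NCO2K (20 equiv, in portions), AcOH, MeOH/CH2Cl2, 0 °C to rt, repeated until complete
Reagents that add atoms: none
Why: Diimide reduction (concerted syn transfer of H2 from HN=NH) saturates both disubstituted C=C bonds, the conjugated one first, without cleaving the O–O bond and without touching either stereocentre (the C6 descriptor changes from R to S only through CIP priorities).

## Compound list

1 | hexa-1,5-diyne | C#CCCC#C | starting material
2 | (1E,5E)-(2,5-dimethylhexa-1,5-diene-1,6-diyl)bis(dimethylalane) | C[Al](C)/C=C(\C)CC/C(C)=C/[Al](C)C | intermediate (not isolated)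
3 | dilithium (1E,5E)-(2,5-dimethylhexa-1,5-diene-1,6-diyl)bis[butyl(dimethyl)aluminate] | [Li+].[Li+].CCCC[Al-](C)(C)/C=C(\C)CC/C(C)=C/[Al-](C)(C)CCCC | intermediate (not isolated)
4 | (2E,6E)-3,6-dimethylocta-2,6-diene-1,8-diol | OC/C=C(\C)CC/C(C)=C/CO | intermediate
5 | (2S,3S,6S,7S)-2,3:6,7-diepoxy-3,6-dimethyloctane-1,8-diol | OC[C@@H]1O[C@@]1(C)CC[C@]1(C)O[C@H]1CO | intermediate
6 | (2S,3R)-3-hydroperoxy-5-[(2S,3S)-3-(hydroxymethyl)-2-methyloxiran-2-yl]-3-methylpentane-1,2-diol | OC[C@H](O)[C@](C)(OO)CC[C@]1(C)O[C@H]1CO | intermediate (not isolated)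
7 | (1S,1'S)-1,1'-[(3R,6R)-3,6-dimethyl-1,2-dioxane-3,6-diyl]di(ethane-1,2-diol) | C[C@]1([C@@H](O)CO)CC[C@](C)([C@@H](O)CO)OO1 | intermediate
8 | (3R,6R)-3,6-dimethyl-1,2-dioxane-3,6-dicarbaldehyde | C[C@]1(C=O)CC[C@](C)(C=O)OO1 | intermediate
9 | (7-bromoheptyl)benzene | BrCCCCCCCc1ccccc1 | starting material
10 | triphenylphosphine | c1ccc(cc1)P(c1ccccc1)c1ccccc1 | starting material
11 | triphenyl(7-phenylheptyl)phosphonium bromide | [Br-].C(CCCCCCc1ccccc1)[P+](c1ccccc1)(c1ccccc1)c1ccccc1 | intermediate
12 | triphenyl(7-phenylheptylidene)phosphorane | C(CCCCCCc1ccccc1)=P(c1ccccc1)(c1ccccc1)c1ccccc1 | intermediate (not isolated)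
13 | (3R,6R)-3,6-dimethyl-6-[(1Z)-8-phenyloct-1-en-1-yl]-1,2-dioxane-3-carbaldehyde | C[C@]1(/C=C\CCCCCCc2ccccc2)CC[C@](C)(C=O)OO1 | intermediate
14 | (diethoxyphosphoryl)acetic acid | CCOP(=O)(CC(=O)O)OCC | starting material
15 | dilithium salt of the (diethoxyphosphoryl)acetic acid dianion | [Li+].[Li+].CCOP(=O)([CH-]C(=O)[O-])OCC | intermediate (not isolated)
16 | (2E)-3-{(3R,6R)-3,6-dimethyl-6-[(1Z)-8-phenyloct-1-en-1-yl]-1,2-dioxan-3-yl}prop-2-enoic acid | C[C@]1(/C=C\CCCCCCc2ccccc2)CC[C@](C)(/C=C/C(=O)O)OO1 | intermediate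
17 | 3-{(3R,6R)-3,6-dimethyl-6-[(1Z)-8-phenyloct-1-en-1-yl]-1,2-dioxan-3-yl}propanoic acid | C[C@]1(/C=C\CCCCCCc2ccccc2)CC[C@](C)(CCC(=O)O)OO1 | intermediate (not isolated)
18 | 3-[(3R,6S)-3,6-dimethyl-6-(8-phenyloctyl)-1,2-dioxan-3-yl]propanoic acid | C[C@]1(CCCCCCCCc2ccccc2)CC[C@](C)(CCC(=O)O)OO1 | target

## Step count and risks

Total steps: 8. Longest linear sequence: 7 (steps 1, 2, 3, 4, 6, 7, 8); step 5 is a one-step side branch.

**Step 3 (one-flask double perhydrolysis) is the most likely to fail.** The second epoxide oxygen, or the secondary hydroxyl freed by the first opening, may attack in place of the hydroperoxide and give tetrahydrofuran or tetrahydropyran products. Partial SN1 character could also erode the inversion. The fallback sets out from 4 and returns at 7; it makes the two C–O bonds in separate operations, so no second epoxide is present during the intermolecular perhydrolysis. Sharpless epoxidation of 4 with only 1 equiv of t-BuOOH (Ti(OiPr)4, L-(+)-diethyl tartrate; 4 recovered, any 5 formed kept) gives (2E)-5-[(2S,3S)-3-(hydroxymethyl)-2-methyloxiran-2-yl]-3-methylpent-2-en-1-ol F1. H2O2 with H3PMo12O40 opens F1 at the tertiary carbon to (2S,3R,6E)-3-hydroperoxy-3,6-dimethyloct-6-ene-1,2,8-triol F2. mCPBA then epoxidises the remaining alkene without facial control, giving 6 and its epoxide epimer (2S,3R)-3-hydroperoxy-5-[(2R,3R)-3-(hydroxymethyl)-2-methyloxiran-2-yl]-3-methylpentane-1,2-diol F3. A trace of camphorsulfonic acid closes both 6-exo, to 7 and to the meso tetraol (1S)-1-[(3R,6S)-6-[(1R)-1,2-dihydroxyethyl]-3,6-dimethyl-1,2-dioxan-3-yl]ethane-1,2-diol F4. Because the first centre is already fixed, the unwanted isomer is a meso diastereomer and not the enantiomer; it is removed by chromatography and 7 enters step 4.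

**Step 6 (mono-Wittig on the dialdehyde)** depends on statistical mono-reaction and on a small α-peroxy dialdehyde surviving a basic ylide. The fallback sets out from 7 and returns at 13, unmasking the aldehydes one at a time. NaIO4 (1 equiv) cleaves one glycol to (3R,6R)-6-[(1S)-1,2-dihydroxyethyl]-3,6-dimethyl-1,2-dioxane-3-carbaldehyde F5, which differs strongly in polarity from 7 and 8 (both recycled). Excess ylide 12 then converts F5 completely into (1S)-1-{(3R,6R)-3,6-dimethyl-6-[(1Z)-8-phenyloct-1-en-1-yl]-1,2-dioxan-3-yl}ethane-1,2-diol F6, the diol only consuming extra ylide as its alkoxide. A second NaIO4 cleavage gives 13.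

**Step 7 (dianion Horner–Wadsworth–Emmons)** may fail because the strongly basic dianion could trigger fragmentation of the α-peroxy aldehyde adduct before olefination. The fallback sets out from 13 and returns at 18, using a neutral stabilised ylide at the cost of two extra steps. Ph3P=CHCO2Me (toluene, 60 °C) gives methyl (2E)-3-{(3R,6R)-3,6-dimethyl-6-[(1Z)-8-phenyloct-1-en-1-yl]-1,2-dioxan-3-yl}prop-2-enoate F7. Diimide as in step 8 gives methyl 3-[(3R,6S)-3,6-dimethyl-6-(8-phenyloctyl)-1,2-dioxan-3-yl]propanoate F8. LiOH in THF/H2O at 0 °C, which the di-tert-alkyl peroxide tolerates because it has no hydrogen on the peroxide carbons, gives 18.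

## Further compounds

F1 | step 3 | (2E)-5-[(2S,3S)-3-(hydroxymethyl)-2-methyloxiran-2-yl]-3-methylpent-2-en-1-ol | OC[C@@H]1O[C@@]1(C)CC/C(C)=C/CO
F2 | step 3 | (2S,3R,6E)-3-hydroperoxy-3,6-dimethyloct-6-ene-1,2,8-triol | OC[C@H](O)[C@](C)(OO)CC/C(C)=C/CO
F3 | step 3 | (2S,3R)-3-hydroperoxy-5-[(2R,3R)-3-(hydroxymethyl)-2-methyloxiran-2-yl]-3-methylpentane-1,2-diol | OC[C@H](O)[C@](C)(OO)CC[C@@]1(C)O[C@@H]1CO
F4 | step 3 | (1S)-1-[(3R,6S)-6-[(1R)-1,2-dihydroxyethyl]-3,6-dimethyl-1,2-dioxan-3-yl]ethane-1,2-diol (meso) | C[C@]1([C@@H](O)CO)CC[C@@](C)([C@H](O)CO)OO1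
F5 | step 6 | (3R,6R)-6-[(1S)-1,2-dihydroxyethyl]-3,6-dimethyl-1,2-dioxane-3-carbaldehyde | C[C@]1([C@@H](O)CO)CC[C@](C)(C=O)OO1
F6 | step 6 | (1S)-1-{(3R,6R)-3,6-dimethyl-6-[(1Z)-8-phenyloct-1-en-1-yl]-1,2-dioxan-3-yl}ethane-1,2-diol | C[C@]1(/C=C\CCCCCCc2ccccc2)CC[C@](C)([C@@H](O)CO)OO1
F7 | step 7 | methyl (2E)-3-{(3R,6R)-3,6-dimethyl-6-[(1Z)-8-phenyloct-1-en-1-yl]-1,2-dioxan-3-yl}prop-2-enoate | C[C@]1(/C=C\CCCCCCc2ccccc2)CC[C@](C)(/C=C/C(=O)OC)OO1
F8 | step 7 | methyl 3-[(3R,6S)-3,6-dimethyl-6-(8-phenyloctyl)-1,2-dioxan-3-yl]propanoate | C[C@]1(CCCCCCCCc2ccccc2)CC[C@](C)(CCC(=O)OC)OO1
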